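# Total synthesis plan for CNP0241021.1 by oxonium ylide [2,3] ring expansion of a linalool-derived tetrahydropyran

## The problem

The target 33 is a cis-2,5-bridged tetrahydrofuran (O, C7, C8, C9, C10) set across a nine-membered oxacycle (O, C10, C1–C6, C7), i.e. an 11-oxabicyclo[6.2.1]undecane, with an α-methylene-γ-lactone spiro-fused at C7 and closed on C6. Both ether carbons are fully substituted (C7: O, C6, C8, C11; C10: O, CH3, C1, C9), so neither can be made by simple SN2 etherification, and a medium ring has to be built directly beside them. Six stereocentres must be set (C4, C5, C6, C7, C8, C10). C10 can come from the chiral pool; the ether bridge can only be cis, so C10 controls C7; C6, as a free hydroxyl, can direct the epoxidation that creates C4 and C5; C8 has no useful neighbour and needs reagent control. The α-methylene lactone and the methacrylate are Michael acceptors, the trisubstituted epoxide is acid-labile, and the β-oxygenated carbonyl arrays (C8/C6 and C8/C10) invite retro-aldol and β-elimination under base, so these groups must appear late and under near-neutral conditions. The enabling feature is the array O–C7(–C8=O)–C6–C5–C4: C7 is α to the C8 carbonyl, bonded to the ring oxygen, and bonded to C6, which is allylic once the C4–C5 epoxide is read as an olefin. Moving the oxygen from C7 to C4 and cutting C6–C7 turns the bicycle into a 2-methyl-2-alkenyltetrahydropyran with a carbenoid at C7, and the ten carbons of that pyran (C1–C6, C9, C10 and both methyls) are those of linalool.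

## Retrosynthesis

**Lactone and C1 ketone (33 ⇒ 32 ⇒ 29).** The C1 carbonyl and the lactone acyl–oxygen bond are taken apart last in the analysis, because the enoate lactone and the ketone next to the tertiary ether are the least robust groups. Triol 29 (C12, C6 and C1 hydroxyls) is the precursor: oxidation of the primary allylic C12 alcohol gives an enal that is trapped by the C6 hydroxyl as a lactol and oxidised on to lactone 32; a separate oxidation at C1 gives 33. The forward reactions must distinguish a primary allylic alcohol from two secondary ones. The lactol can only close on C6 because C8 is already esterified.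

**Epoxide (29 ⇒ 28 ⇒ 27).** Both C–O bonds of the epoxide are cut back to the Z C4=C5 olefin of allylic alcohol 27. This is preferred over epoxidising after lactonisation, where no directing group is left and a peracid would be expected on the opposite, peripheral face. The free C6 hydroxyl is used to deliver oxygen syn, which is the relationship found in the target (epoxide oxygen and C6 oxygen cis on the ring). The forward step also needs chemoselectivity over the C11=C13 and methacrylate olefins.

**C8 ester (27 ⇒ 26 ⇒ 25 ⇒ 24).** The methacrylate is cut at the acyl–oxygen bond and the C8 carbinol is traced to the ketone of 24. The C6 oxygen stays masked as a 2,2,2-trichloroethyl carbonate through reduction and acylation, so that the two secondary oxygens on either side of C7 are never free together. C8 is set by a catalyst-controlled reduction (fully substituted C7 versus the C9 methylene). The carbonate is then removed reductively, which a methacrylate tolerates.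

**Key disconnection (24 ⇒ 23 ⇒ 22).** The C6–C7 and O–C7 bonds are cut and O–C4 is re-formed. Ketone 24 thus becomes vinyl diazoketone 22 by way of oxonium ylide 23. Against the neighbouring cuts (C5–C6 by organometallic ring closure; O–C7/O–C6 by oxidative cyclisation on a chain), this one needs no medium-ring closure at all: the six-membered ring grows to nine while the five-membered ring forms. It also creates C7, C6 and the Z olefin from the single C4 centre. The precursor is monocyclic, with only C4, C10 and a control centre at C1. The forward reaction must favour ylide formation over other carbenoid pathways and must pass through the pyran conformer with the alkenyl group equatorial.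

**Diazoketone side chain (22 ⇒ 21 ⇒ 20 ⇒ 15 + 19).** The diazo group is removed (diazo transfer to the doubly activated C7 methylene of β,γ-unsaturated ketone 21). The C7–C8 bond is then cut to aldehyde 15 and allylboronate 19, via alcohol 20. Allylboration is chosen over zinc or indium Barbier chemistry because reducing metals would cleave the trichloroethyl carbonate. Boronate 19 comes from 2-methylenepropane-1,3-diol 16 through 17 and 18.

**Enol carbonate and C8 aldehyde (15 ⇒ 13 ⇒ 12 ⇒ 11 ⇒ 10).** The enol carbonate is cut at the O–acyl bond to the enolate of aldehyde 12, which comes from alcohol 11 and PMB ether 10. The C8 aldehyde of 15 is traced to the vinyl group of 13 by anti-Markovnikov oxidation via borane 14. The order matters: the carbonate is installed while 12 is the only enolisable carbonyl compound, and the second aldehyde is unveiled afterwards under non-basic conditions.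

**Pyran (10 ⇒ 9 ⇒ 8).** The O–C10 bond is cut to hydroxy vinyl epoxide 8. With an alkyl group on C10 the tertiary hydroxyl would attack C1 (5-exo) and give the furanoid isomer. A vinyl group on C10 stabilises positive charge there and enforces 6-endo opening with inversion. The same vinyl group later becomes C9H2–C8HO, so it costs no extra carbon. The cyclisation places the C1 oxygen cis to the C10 methyl. This later lets the silyl ether sit equatorial in the pyran chair that has both methyls axial and the two reacting arms equatorial.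

**Vinyl epoxide from linalool (8 ⇒ 7 ⇒ 6 ⇒ 5 ⇒ 4 ⇒ 3 ⇒ 1).** The vinyl epoxide comes from epoxy aldehyde 7 by methylenation. Aldehyde 7 comes from epoxy alcohol 6, and 6 from E-allylic alcohol 5 by asymmetric epoxidation, which sets C1 and C10 under reagent control. Alcohol 5 arises by allylic oxidation of the E-methyl of PMB ether 4. The linalool vinyl group is converted first into the C5–C6 hydroxyethyl arm (diol 3, then 4), so that only one vinyl group is ever present. (R)-Linalool 1 supplies C4 with the configuration needed.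

## Roads not taken

**Alternative 1: osmium oxidative cyclisation to the spiro tetrahydrofuran–lactone.**
- Cut: the O–C7 and O–C6 bonds, on an open chain; the nine-membered ring is left for later.
- Forward key step: the precursor of A1 presents its C1,C10-diol to osmium. The osmium(VI) glycolate adds across a Z C6=C7 olefin on one face, forming O–C7 and O–C6 together, closing the cis-2,5-tetrahydrofuran and letting the new C6 hydroxyl lactonise onto the C12 ester to give A1.
- Merits: syn addition is stereospecific, so C6 and C7 follow from olefin geometry and from C10; every reaction type is established.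
- Weak points here: A1 still lacks the medium ring, which would have to be closed between C1 and C5 on a compound flanked by two fully substituted ether carbons. The exocyclic methylene must be added at a hindered lactone α-carbon. The cyclisation must create a fully substituted C7 from a trisubstituted olefin, the slow case of this reaction.
- Comparison: for the C6/C7 relationship this road is more predictable than the chosen plan. Against that, the ring expansion delivers the medium ring, the ring junction and the C11–C13 unit in one event, with no ring closure of a nine-membered chain.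

**Alternative 2: Nozaki–Hiyama–Kishi closure at C5–C6.**
- Cut: the C5–C6 bond.
- Forward key step: the precursor of A2 carries a Z-alkenyl iodide at C5 and an aldehyde at C6 on a preformed tetrahydrofuran; nickel-catalysed chromium(II) addition closes the nine-membered ring to allylic alcohol A2.
- Merits: the coupling tolerates ester, ketone and methacrylate. It is convergent and late. A2 already holds the methacrylate, the C1 ketone and the acrylate carbon at the right oxidation level, so its endgame is clearly shorter than the seven steps needed after the ring expansion here.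
- Weak points here: a nine-membered ring is closed by C–C bond formation at a neopentyl aldehyde on the fully substituted C7, with the usual entropic and transannular penalties, high dilution and stoichiometric chromium. The C6 configuration is left to the conformation of the closing ring. The whole difficulty of the C7 ether centre is moved into the fragment synthesis.
- Comparison: this road is safer in reaction type and better in endgame length. The chosen plan answers with a ring growth in place of a ring closure, and with C6, C7 and the Z geometry all derived from one stereocentre.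

**Alternative 3: ketene cycloaddition, then Baeyer–Villiger oxygen insertion.**
- Cut: the lactone O–C6 bond.
- Forward key step: the precursor of A3 carries a four-membered ketone across C6–C7–C11–C12, made by adding chloro(methyl)ketene to a C6=C7 enol ether of the oxabicycle. Peroxide inserts oxygen between C12 and C6 with retention to give A3.
- Merits: the migrating-group preference and retention are among the most dependable in oxidation chemistry. The spiro centre is made on the exposed face. The chloro-methyl pair can only eliminate outward, since C7 has no hydrogen.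
- Weak points here: the oxabicycle with its Z C4=C5 olefin must already exist, so the medium-ring problem is only deferred. The peroxidic reagent must spare or correctly epoxidise that olefin without a directing group. A3 has the wrong C8 configuration and needs an inversion.
- Comparison: for the lactone itself this road is more reliable than the oxidation–lactonisation used here. The chosen plan needs no separate lactone annulation, because C11–C13 arrive on the carbenoid and C6 arrives oxygenated.

Key step: step 19

## Route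

Remark on numbering: locants C1–C13 are those of the target's ten-membered carbocycle and its three-carbon branch (C7–O–C10 ether bridge) and are used for all intermediates.

Assumption: the C1 silyl ether centre is only a conformational control element and is erased in the last step; stereochemical outcomes of steps 19, 20 and 23 are predictions.

Step 1
Reactants: 1 (R)-linalool
Product: 3 (3R)-3,7-dimethyloct-6-ene-1,3-diol, via alkyl-9-BBN adduct 2 (not isolated)
Conditions: 9-BBN (2.2 equiv), THF, 0 °C to rt; then NaOH, H2O2, 0 °C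
Reagents that add atoms: hydrogen peroxide, OO
Why: Anti-Markovnikov hydroboration–oxidation; 9-BBN selects the monosubstituted vinyl group over the trisubstituted olefin and the carbinol centre is not touched.

Step 2
Reactants: 3 (3R)-3,7-dimethyloct-6-ene-1,3-diol
Product: 4 (3R)-1-[(4-methoxybenzyl)oxy]-3,7-dimethyloct-6-en-3-ol
Conditions: NaH (1.05 equiv), PMBCl, n-Bu4NI (cat.), THF/DMF, 0 °C to rt
Reagents that add atoms: 4-methoxybenzyl chloride, COc1ccc(CCl)cc1
Why: Williamson etherification; the primary alkoxide forms and reacts much faster than the hindered tertiary one.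

Step 3
Reactants: 4 (3R)-1-[(4-methoxybenzyl)oxy]-3,7-dimethyloct-6-en-3-ol
Product: 5 (2E,6R)-8-[(4-methoxybenzyl)oxy]-2,6-dimethyloct-2-ene-1,6-diol
Conditions: SeO2 (0.3 equiv), t-BuOOH, salicylic acid (cat.), CH2Cl2, rt
Reagents that add atoms: selenium dioxide, O=[Se]=O; tert-butyl hydroperoxide, CC(C)(C)OO
Why: Riley allylic oxidation (ene reaction then [2,3] shift), which on a gem-dimethyl olefin oxidises the E-methyl and gives the E-allylic alcohol that becomes C9.

Step 4
Reactants: 5 (2E,6R)-8-[(4-methoxybenzyl)oxy]-2,6-dimethyloct-2-ene-1,6-diol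
Product: 6 {(2S,3S)-3-[(3R)-3-hydroxy-5-[(4-methoxybenzyl)oxy]-3-methylpentyl]-2-methyloxiran-2-yl}methanol
Conditions: Ti(Oi-Pr)4 (10 mol%), L-(+)-diethyl tartrate (12 mol%), t-BuOOH, 4 Å MS, CH2Cl2, −20 °C
Reagents that add atoms: tert-butyl hydroperoxide, CC(C)(C)OO
Why: Sharpless asymmetric epoxidation of the primary E-allylic alcohol under reagent control; L-(+)-tartrate should give the (2S,3S)-epoxide as with other E-2,3-disubstituted allylic alcohols, setting C1 and C10, while catalytic titanium and low temperature keep the distant tertiary hydroxyl from opening the epoxide.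

Step 5
Reactants: 6 {(2S,3S)-3-[(3R)-3-hydroxy-5-[(4-methoxybenzyl)oxy]-3-methylpentyl]-2-methyloxiran-2-yl}methanol
Product: 7 (2R,3S)-3-[(3R)-3-hydroxy-5-[(4-methoxybenzyl)oxy]-3-methylpentyl]-2-methyloxirane-2-carbaldehyde
Conditions: Dess–Martin periodinane, NaHCO3, CH2Cl2, 0 °C
Reagents that add atoms: none
Why: Dess–Martin oxidation under buffered conditions; the aldehyde has no α-hydrogen and cannot epimerise, and the tertiary alcohol is inert.

Step 6
Reactants: 7 (2R,3S)-3-[(3R)-3-hydroxy-5-[(4-methoxybenzyl)oxy]-3-methylpentyl]-2-methyloxirane-2-carbaldehyde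
Product: 8 (3R)-1-[(2S,3S)-3-ethenyl-3-methyloxiran-2-yl]-5-[(4-methoxybenzyl)oxy]-3-methylpentan-3-ol
Conditions: Ph3PCH3Br (1.5 equiv), KHMDS (1.4 equiv), THF, −78 to 0 °C
Reagents that add atoms: methyltriphenylphosphonium bromide, C[P+](c1ccccc1)(c1ccccc1)c1ccccc1.[Br-]
Why: Wittig methylenation; the ylide is too weakly basic to turn the tertiary alcohol into an alkoxide, so base-induced 5-exo opening of the epoxide is avoided.

Step 7
Reactants: 8 (3R)-1-[(2S,3S)-3-ethenyl-3-methyloxiran-2-yl]-5-[(4-methoxybenzyl)oxy]-3-methylpentan-3-ol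
Product: 9 (2R,3S,6R)-2-ethenyl-6-{2-[(4-methoxybenzyl)oxy]ethyl}-2,6-dimethyloxan-3-ol
Conditions: CSA (10 mol%), CH2Cl2, −40 to 0 °C
Reagents that add atoms: none
Why: Acid-catalysed hydroxy-epoxide cyclisation in the vinyl-epoxide-directed 6-endo mode: the vinyl group stabilises charge at the tertiary allylic C10, so the C4 hydroxyl attacks there with inversion and not at C1 (5-exo); this sets C10 (R) and leaves the C1 oxygen cis to the C10 methyl.

Step 8
Reactants: 9 (2R,3S,6R)-2-ethenyl-6-{2-[(4-methoxybenzyl)oxy]ethyl}-2,6-dimethyloxan-3-ol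
Product: 10 tert-butyl{[(2R,3S,6R)-2-ethenyl-6-{2-[(4-methoxybenzyl)oxy]ethyl}-2,6-dimethyloxan-3-yl]oxy}dimethylsilane
Conditions: TBSOTf, 2,6-lutidine, CH2Cl2, −78 to 0 °C
Reagents that add atoms: tert-butyldimethylsilyl trifluoromethanesulfonate, CC(C)(C)[Si](C)(C)OS(=O)(=O)C(F)(F)F
Why: Silylation of a hindered secondary alcohol with the silyl triflate; a silyl ether is chosen because its oxygen is a poor ylide former in step 19.

Step 9
Reactants: 10 tert-butyl{[(2R,3S,6R)-2-ethenyl-6-{2-[(4-methoxybenzyl)oxy]ethyl}-2,6-dimethyloxan-3-yl]oxy}dimethylsilane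
Product: 11 2-[(2R,5S,6R)-5-{[tert-butyl(dimethyl)silyl]oxy}-6-ethenyl-2,6-dimethyloxan-2-yl]ethan-1-ol
Conditions: DDQ, CH2Cl2/pH 7 buffer, 0 °C
Reagents that add atoms: none
Why: Oxidative cleavage of the PMB ether; neutral conditions leave the silyl ether, the vinyl group and the tertiary ethers intact.

Step 10
Reactants: 11 2-[(2R,5S,6R)-5-{[tert-butyl(dimethyl)silyl]oxy}-6-ethenyl-2,6-dimethyloxan-2-yl]ethan-1-ol
Product: 12 2-[(2R,5S,6R)-5-{[tert-butyl(dimethyl)silyl]oxy}-6-ethenyl-2,6-dimethyloxan-2-yl]acetaldehyde
Conditions: Dess–Martin periodinane, NaHCO3, CH2Cl2, 0 °C; used without chromatography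
Reagents that add atoms: none
Why: Dess–Martin oxidation; the buffered, amine-free medium avoids β-elimination of the ring oxygen from this β-alkoxy aldehyde.

Step 11
Reactants: 12 2-[(2R,5S,6R)-5-{[tert-butyl(dimethyl)silyl]oxy}-6-ethenyl-2,6-dimethyloxan-2-yl]acetaldehyde
Product: 13 (E)-2-[(2R,5S,6R)-5-{[tert-butyl(dimethyl)silyl]oxy}-6-ethenyl-2,6-dimethyloxan-2-yl]ethenyl 2,2,2-trichloroethyl carbonate
Conditions: KHMDS, THF, −78 °C, 10 min; then ClCO2CH2CCl3, −78 °C
Reagents that add atoms: 2,2,2-trichloroethyl chloroformate, ClC(=O)OCC(Cl)(Cl)Cl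
Why: O-acylation of a potassium aldehyde enolate by a chloroformate; with the fully substituted C4 on the α-carbon the enolate should form with that group trans to oxygen, giving the E-enol carbonate, and short enolate lifetime at −78 °C limits E1cB loss of the ring oxygen.

Step 12
Reactants: 13 (E)-2-[(2R,5S,6R)-5-{[tert-butyl(dimethyl)silyl]oxy}-6-ethenyl-2,6-dimethyloxan-2-yl]ethenyl 2,2,2-trichloroethyl carbonate
Product: 15 (E)-2-[(2R,5S,6R)-5-{[tert-butyl(dimethyl)silyl]oxy}-2,6-dimethyl-6-(2-oxoethyl)oxan-2-yl]ethenyl 2,2,2-trichloroethyl carbonate, via alkylborane 14 (not isolated)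
Conditions: 9-BBN, THF, 0 °C to rt; then NMO (excess), TPAP (10 mol%), 4 Å MS, CH2Cl2, rt
Reagents that add atoms: N-methylmorpholine N-oxide, C[N+]1([O-])CCOCC1
Why: Anti-Markovnikov hydroboration of the only terminal olefin, followed by amine-oxide oxidation of the B–C bond and Ley–Griffith oxidation to the aldehyde in one pot; no hydroxide or peroxide is used, so the enol carbonate should survive.

Step 13
Reactants: 16 2-methylenepropane-1,3-diol
Product: 17 2-({[tert-butyl(dimethyl)silyl]oxy}methyl)prop-2-en-1-ol
Conditions: NaH (1.0 equiv), THF, 0 °C; then TBSCl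
Reagents that add atoms: tert-butyldimethylsilyl chloride, CC(C)(C)[Si](C)(C)Cl
Why: Monosilylation of a symmetrical diol through its sparingly soluble monoalkoxide.

Step 14
Reactants: 17 2-({[tert-butyl(dimethyl)silyl]oxy}methyl)prop-2-en-1-ol
Product: 18 2-({[tert-butyl(dimethyl)silyl]oxy}methyl)prop-2-en-1-yl acetate
Conditions: Ac2O, pyridine, DMAP (cat.), CH2Cl2, 0 °C
Reagents that add atoms: acetic anhydride, CC(=O)OC(C)=O
Why: Standard acetylation to provide the leaving group for allylic borylation.

Step 15
Reactants: 18 2-({[tert-butyl(dimethyl)silyl]oxy}methyl)prop-2-en-1-yl acetate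
Product: 19 tert-butyldimethyl{[2-((4,4,5,5-tetramethyl-1,3,2-dioxaborolan-2-yl)methyl)prop-2-en-1-yl]oxy}silane
Conditions: B2pin2, Pd2(dba)3 (2.5 mol%), DMSO, 50 °C
Reagents that add atoms: bis(pinacolato)diboron, CC1(C)OB(OC1(C)C)B1OC(C)(C)C(C)(C)O1
Why: Palladium-catalysed Miyaura-type borylation of an allylic acetate via the π-allyl complex; the 2-substituted allyl unit is symmetrical, so no regiochemical issue arises.

Step 16
Reactants: 15 (E)-2-[(2R,5S,6R)-5-{[tert-butyl(dimethyl)silyl]oxy}-2,6-dimethyl-6-(2-oxoethyl)oxan-2-yl]ethenyl 2,2,2-trichloroethyl carbonate; 19 tert-butyldimethyl{[2-((4,4,5,5-tetramethyl-1,3,2-dioxaborolan-2-yl)methyl)prop-2-en-1-yl]oxy}silane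
Product: 20 2,2,2-trichloroethyl (E)-2-[(2R,5S,6R)-5-{[tert-butyl(dimethyl)silyl]oxy}-6-[4-({[tert-butyl(dimethyl)silyl]oxy}methyl)-2-hydroxypent-4-en-1-yl]-2,6-dimethyloxan-2-yl]ethenyl carbonate (both C8 epimers)
Conditions: toluene, 4 Å MS, rt to 40 °C; then aqueous NaHCO3 work-up
Reagents that add atoms: none
Why: Allylboration of an aldehyde through a closed six-membered transition state; neutral and metal-free, so the reducible trichloroethyl carbonate and the β-alkoxy aldehyde are tolerated, and the C8 configuration is irrelevant because it is oxidised next.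

Step 17
Reactants: 20 2,2,2-trichloroethyl (E)-2-[(2R,5S,6R)-5-{[tert-butyl(dimethyl)silyl]oxy}-6-[4-({[tert-butyl(dimethyl)silyl]oxy}methyl)-2-hydroxypent-4-en-1-yl]-2,6-dimethyloxan-2-yl]ethenyl carbonate (both C8 epimers)
Product: 21 2,2,2-trichloroethyl (E)-2-[(2R,5S,6R)-5-{[tert-butyl(dimethyl)silyl]oxy}-6-[4-({[tert-butyl(dimethyl)silyl]oxy}methyl)-2-oxopent-4-en-1-yl]-2,6-dimethyloxan-2-yl]ethenyl carbonate
Conditions: Dess–Martin periodinane, NaHCO3, CH2Cl2, 0 °C
Reagents that add atoms: none
Why: Dess–Martin oxidation gives the β,γ-unsaturated ketone without base, so the olefin does not move into conjugation.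

Step 18
Reactants: 21 2,2,2-trichloroethyl (E)-2-[(2R,5S,6R)-5-{[tert-butyl(dimethyl)silyl]oxy}-6-[4-({[tert-butyl(dimethyl)silyl]oxy}methyl)-2-oxopent-4-en-1-yl]-2,6-dimethyloxan-2-yl]ethenyl carbonate
Product: 22 2,2,2-trichloroethyl (E)-2-[(2R,5S,6R)-5-{[tert-butyl(dimethyl)silyl]oxy}-6-[4-({[tert-butyl(dimethyl)silyl]oxy}methyl)-3-diazo-2-oxopent-4-en-1-yl]-2,6-dimethyloxan-2-yl]ethenyl carbonate
Conditions: p-ABSA, DBU (1.1 equiv), MeCN, 0 °C; used at once
Reagents that add atoms: 4-acetamidobenzenesulfonyl azide, CC(=O)Nc1ccc(cc1)S(=O)(=O)N=[N+]=[N-]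
Why: Regitz diazo transfer to the methylene activated by both the ketone and the vinyl group (C7), which is far more acidic than the neopentyl C9 methylene; this is the usual entry to vinyl diazocarbonyl compounds.

Step 19
Reactants: 22 2,2,2-trichloroethyl (E)-2-[(2R,5S,6R)-5-{[tert-butyl(dimethyl)silyl]oxy}-6-[4-({[tert-butyl(dimethyl)silyl]oxy}methyl)-3-diazo-2-oxopent-4-en-1-yl]-2,6-dimethyloxan-2-yl]ethenyl carbonate
Product: 24 (1S,4Z,6R,7R,10R)-1-{[tert-butyl(dimethyl)silyl]oxy}-7-[3-{[tert-butyl(dimethyl)silyl]oxy}prop-1-en-2-yl]-4,10-dimethyl-8-oxo-7,10-epoxycyclodec-4-en-6-yl 2,2,2-trichloroethyl carbonate, via bicyclic oxonium ylide 23 (not isolated)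
Conditions: Cu(hfacac)2 (10 mol%), CH2Cl2, reflux, slow addition of 22
Reagents that add atoms: none
Why: Proposed new method: the copper carbenoid formed at C7 from 22 is captured by the pyran oxygen, five atoms away, to give oxonium ylide 23, which undergoes a suprafacial [2,3]-sigmatropic shift in which C7 bonds to C6 of the enol carbonate while the O–C4 bond breaks. The closest known reaction type is the copper- or rhodium-catalysed oxonium ylide formation and [2,3] rearrangement of 2-vinyltetrahydropyranyl diazoketones to 11-oxabicyclo[6.2.1]undecenones; new here are the alkenyl group on the carbenoid carbon, the fully substituted C4 and the carbonate on the migrating terminus. The tetrahydrofuran closes by O–C7 bond formation as a five-membered ylide (5-exo attack of an ether lone pair on the carbenoid), and the nine-membered ring is not closed but grown from the six-membered one by three atoms through a five-membered envelope transition state. C7 is set by C10, because only the cis-fused ylide can deliver C6 to the face that leaves a cis 2,5-bridge. C6 and the Z geometry are set together by the C4 centre, which is consumed: in the chair with C9 and the alkenyl arm equatorial (both methyls axial, the C1 silyl ether equatorial) the carbenoid carbon sits axial on oxygen, C3 ends cis to C6, and the E-enol carbonate then places its oxygen to give (6R). The step needs ylide formation to beat insertion into the C1–H bond, cyclopropene formation from the vinylcarbenoid and [1,2] shift; the copper catalyst, the short tether and the weakly basic silyl and carbonate oxygens favour the ylide, and the acyloxy group stabilises positive character at C6 during the shift.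

Step 20
Reactants: 24 (1S,4Z,6R,7R,10R)-1-{[tert-butyl(dimethyl)silyl]oxy}-7-[3-{[tert-butyl(dimethyl)silyl]oxy}prop-1-en-2-yl]-4,10-dimethyl-8-oxo-7,10-epoxycyclodec-4-en-6-yl 2,2,2-trichloroethyl carbonate
Product: 25 (1S,4Z,6R,7S,8S,10R)-1-{[tert-butyl(dimethyl)silyl]oxy}-7-[3-{[tert-butyl(dimethyl)silyl]oxy}prop-1-en-2-yl]-8-hydroxy-4,10-dimethyl-7,10-epoxycyclodec-4-en-6-yl 2,2,2-trichloroethyl carbonate
Conditions: (R)-2-methyl-CBS-oxazaborolidine (0.3 equiv), catecholborane, toluene, −78 to −40 °C
Reagents that add atoms: none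
Why: Corey–Bakshi–Shibata reduction under catalyst control: the fully substituted C7 acts as the large group and the C9 methylene as the small one, so the (R)-catalyst should give the (8S)-alcohol (hydroxyl on the face of the C7 alkenyl group); catecholborane at low temperature does not hydroborate the olefins.

Step 21
Reactants: 25 (1S,4Z,6R,7S,8S,10R)-1-{[tert-butyl(dimethyl)silyl]oxy}-7-[3-{[tert-butyl(dimethyl)silyl]oxy}prop-1-en-2-yl]-8-hydroxy-4,10-dimethyl-7,10-epoxycyclodec-4-en-6-yl 2,2,2-trichloroethyl carbonate
Product: 26 (1S,4Z,6R,7S,8S,10R)-1-{[tert-butyl(dimethyl)silyl]oxy}-7-[3-{[tert-butyl(dimethyl)silyl]oxy}prop-1-en-2-yl]-4,10-dimethyl-6-{[(2,2,2-trichloroethoxy)carbonyl]oxy}-7,10-epoxycyclodec-4-en-8-yl 2-methylprop-2-enoate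
Conditions: methacrylic anhydride, Et3N, DMAP, BHT (cat.), CH2Cl2, 0 °C to rt
Reagents that add atoms: methacrylic anhydride, CC(=C)C(=O)OC(=O)C(C)=C
Why: DMAP-catalysed acylation of the only free hydroxyl; the C6 oxygen is still a carbonate, so there is no regiochemical question.

Step 22
Reactants: 26 (1S,4Z,6R,7S,8S,10R)-1-{[tert-butyl(dimethyl)silyl]oxy}-7-[3-{[tert-butyl(dimethyl)silyl]oxy}prop-1-en-2-yl]-4,10-dimethyl-6-{[(2,2,2-trichloroethoxy)carbonyl]oxy}-7,10-epoxycyclodec-4-en-8-yl 2-methylprop-2-enoate
Product: 27 (1S,4Z,6R,7R,8S,10R)-1-{[tert-butyl(dimethyl)silyl]oxy}-7-[3-{[tert-butyl(dimethyl)silyl]oxy}prop-1-en-2-yl]-6-hydroxy-4,10-dimethyl-7,10-epoxycyclodec-4-en-8-yl 2-methylprop-2-enoate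
Conditions: Zn dust, AcOH, THF, 0 °C to rt
Reagents that add atoms: none
Why: Reductive fragmentation of the 2,2,2-trichloroethyl carbonate (zinc insertion, β-elimination, loss of CO2); methacrylate, silyl ethers and the allylic alcohol are inert to zinc in acetic acid.

Step 23
Reactants: 27 (1S,4Z,6R,7R,8S,10R)-1-{[tert-butyl(dimethyl)silyl]oxy}-7-[3-{[tert-butyl(dimethyl)silyl]oxy}prop-1-en-2-yl]-6-hydroxy-4,10-dimethyl-7,10-epoxycyclodec-4-en-8-yl 2-methylprop-2-enoate
Product: 28 (1S,4R,5S,6R,7R,8S,10R)-1-{[tert-butyl(dimethyl)silyl]oxy}-7-[3-{[tert-butyl(dimethyl)silyl]oxy}prop-1-en-2-yl]-6-hydroxy-4,10-dimethyl-4,5:7,10-diepoxycyclodecan-8-yl 2-methylprop-2-enoate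
Conditions: VO(acac)2 (5 mol%), t-BuOOH (1.2 equiv), CH2Cl2, 0 °C
Reagents that add atoms: tert-butyl hydroperoxide, CC(C)(C)OO
Why: Hydroxyl-directed epoxidation through a vanadate ester; in eight- and nine-membered cycloalkenols this reagent delivers oxygen syn to the hydroxyl (opposite to peracids), which is the (4R,5S) epoxide of the target, and the allylic trisubstituted olefin should react far faster than the homoallylic C11=C13 olefin or the electron-poor methacrylate.

Step 24
Reactants: 28 (1S,4R,5S,6R,7R,8S,10R)-1-{[tert-butyl(dimethyl)silyl]oxy}-7-[3-{[tert-butyl(dimethyl)silyl]oxy}prop-1-en-2-yl]-6-hydroxy-4,10-dimethyl-4,5:7,10-diepoxycyclodecan-8-yl 2-methylprop-2-enoate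
Product: 29 (1S,4R,5S,6R,7R,8S,10R)-1,6-dihydroxy-7-(3-hydroxyprop-1-en-2-yl)-4,10-dimethyl-4,5:7,10-diepoxycyclodecan-8-yl 2-methylprop-2-enoate
Conditions: HF·pyridine, excess pyridine, THF, 0 °C to rt
Reagents that add atoms: none
Why: Fluoride-mediated cleavage of both silyl ethers; buffering with pyridine is intended to protect the trisubstituted epoxide and avoids the basic conditions that would trigger epoxide migration or acyl shift.

Step 25
Reactants: 29 (1S,4R,5S,6R,7R,8S,10R)-1,6-dihydroxy-7-(3-hydroxyprop-1-en-2-yl)-4,10-dimethyl-4,5:7,10-diepoxycyclodecan-8-yl 2-methylprop-2-enoate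
Product: 32 (1S,4R,5S,6R,7S,8S,10R)-1-hydroxy-4,10-dimethyl-11-methylidene-12-oxo-4,5:7,10-diepoxy-6,12-olide 8-(2-methylprop-2-enoate) (the 1-hydroxy analogue of the target), via C12 enal 30 (not isolated), via lactol 31 (not isolated)
Conditions: activated MnO2 (excess), CH2Cl2, rt
Reagents that add atoms: none
Why: Manganese dioxide oxidises only the primary allylic alcohol; the enal is trapped by the C6 hydroxyl as a five-membered lactol, which is oxidised on to the α-methylene-γ-lactone (the standard 2-methylene-1,4-diol lactonisation), while the non-allylic C1 alcohol is untouched and C8 is blocked as its ester.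

Step 26
Reactants: 32 (1S,4R,5S,6R,7S,8S,10R)-1-hydroxy-4,10-dimethyl-11-methylidene-12-oxo-4,5:7,10-diepoxy-6,12-olide 8-(2-methylprop-2-enoate)
Product: 33 CNP0241021.1, (4R,5S,6R,7S,8S,10R)-4,10-dimethyl-11-methylidene-1,12-dioxo-4,5:7,10-diepoxy-6,12-olide 8-(2-methylprop-2-enoate)
Conditions: Dess–Martin periodinane, NaHCO3, CH2Cl2, 0 °C to rt
Reagents that add atoms: none
Why: Dess–Martin oxidation of the last free secondary alcohol under buffered conditions that the epoxide, the enoate lactone and the methacrylate tolerate; no stereocentre is touched.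

## Compound list

1 | (R)-linalool, (3R)-3,7-dimethylocta-1,6-dien-3-ol | C=C[C@](C)(O)CCC=C(C)C | starting material
2 | 9-[(3S)-3-hydroxy-3,7-dimethyloct-6-en-1-yl]-9-borabicyclo[3.3.1]nonane | CC(C)=CCC[C@@](C)(O)CCB1C2CCCC1CCC2 | intermediate (not isolated)
3 | (3R)-3,7-dimethyloct-6-ene-1,3-diol | CC(C)=CCC[C@@](C)(O)CCO | intermediate
4 | (3R)-1-[(4-methoxybenzyl)oxy]-3,7-dimethyloct-6-en-3-ol | CC(C)=CCC[C@@](C)(O)CCOCc1ccc(OC)cc1 | intermediate
5 | (2E,6R)-8-[(4-methoxybenzyl)oxy]-2,6-dimethyloct-2-ene-1,6-diol | OC/C(C)=C/CC[C@@](C)(O)CCOCc1ccc(OC)cc1 | intermediate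
6 | {(2S,3S)-3-[(3R)-3-hydroxy-5-[(4-methoxybenzyl)oxy]-3-methylpentyl]-2-methyloxiran-2-yl}methanol | COc1ccc(COCC[C@](C)(O)CC[C@@H]2O[C@@]2(C)CO)cc1 | intermediate
7 | (2R,3S)-3-[(3R)-3-hydroxy-5-[(4-methoxybenzyl)oxy]-3-methylpentyl]-2-methyloxirane-2-carbaldehyde | COc1ccc(COCC[C@](C)(O)CC[C@@H]2O[C@@]2(C)C=O)cc1 | intermediate
8 | (3R)-1-[(2S,3S)-3-ethenyl-3-methyloxiran-2-yl]-5-[(4-methoxybenzyl)oxy]-3-methylpentan-3-ol | COc1ccc(COCC[C@](C)(O)CC[C@@H]2O[C@@]2(C)C=C)cc1 | intermediate
9 | (2R,3S,6R)-2-ethenyl-6-{2-[(4-methoxybenzyl)oxy]ethyl}-2,6-dimethyloxan-3-ol | C=C[C@@]1(C)O[C@@](C)(CCOCc2ccc(OC)cc2)CC[C@@H]1O | intermediate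
10 | tert-butyl{[(2R,3S,6R)-2-ethenyl-6-{2-[(4-methoxybenzyl)oxy]ethyl}-2,6-dimethyloxan-3-yl]oxy}dimethylsilane | C=C[C@@]1(C)O[C@@](C)(CCOCc2ccc(OC)cc2)CC[C@@H]1O[Si](C)(C)C(C)(C)C | intermediate
11 | 2-[(2R,5S,6R)-5-{[tert-butyl(dimethyl)silyl]oxy}-6-ethenyl-2,6-dimethyloxan-2-yl]ethan-1-ol | C=C[C@@]1(C)O[C@@](C)(CCO)CC[C@@H]1O[Si](C)(C)C(C)(C)C | intermediate
12 | 2-[(2R,5S,6R)-5-{[tert-butyl(dimethyl)silyl]oxy}-6-ethenyl-2,6-dimethyloxan-2-yl]acetaldehyde | C=C[C@@]1(C)O[C@@](C)(CC=O)CC[C@@H]1O[Si](C)(C)C(C)(C)C | intermediate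
13 | (E)-2-[(2R,5S,6R)-5-{[tert-butyl(dimethyl)silyl]oxy}-6-ethenyl-2,6-dimethyloxan-2-yl]ethenyl 2,2,2-trichloroethyl carbonate | C=C[C@@]1(C)O[C@@](C)(/C=C/OC(=O)OCC(Cl)(Cl)Cl)CC[C@@H]1O[Si](C)(C)C(C)(C)C | intermediate
14 | 9-BBN adduct of 13 at the terminal vinyl carbon (C8–B) | B1(C2CCCC1CCC2)CC[C@@]1(C)O[C@@](C)(/C=C/OC(=O)OCC(Cl)(Cl)Cl)CC[C@@H]1O[Si](C)(C)C(C)(C)C | intermediate (not isolated)
15 | (E)-2-[(2R,5S,6R)-5-{[tert-butyl(dimethyl)silyl]oxy}-2,6-dimethyl-6-(2-oxoethyl)oxan-2-yl]ethenyl 2,2,2-trichloroethyl carbonate | O=CC[C@@]1(C)O[C@@](C)(/C=C/OC(=O)OCC(Cl)(Cl)Cl)CC[C@@H]1O[Si](C)(C)C(C)(C)C | intermediate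
16 | 2-methylenepropane-1,3-diol | OCC(=C)CO | starting material
17 | 2-({[tert-butyl(dimethyl)silyl]oxy}methyl)prop-2-en-1-ol | C=C(CO)CO[Si](C)(C)C(C)(C)C | intermediate
18 | 2-({[tert-butyl(dimethyl)silyl]oxy}methyl)prop-2-en-1-yl acetate | C=C(COC(C)=O)CO[Si](C)(C)C(C)(C)C | intermediate
19 | tert-butyldimethyl{[2-((4,4,5,5-tetramethyl-1,3,2-dioxaborolan-2-yl)methyl)prop-2-en-1-yl]oxy}silane | C=C(CB1OC(C)(C)C(C)(C)O1)CO[Si](C)(C)C(C)(C)C | intermediate
20 | 2,2,2-trichloroethyl (E)-2-[(2R,5S,6R)-5-{[tert-butyl(dimethyl)silyl]oxy}-6-[4-({[tert-butyl(dimethyl)silyl]oxy}methyl)-2-hydroxypent-4-en-1-yl]-2,6-dimethyloxan-2-yl]ethenyl carbonate (C8 epimers) | C=C(CO[Si](C)(C)C(C)(C)C)CC(O)C[C@@]1(C)O[C@@](C)(/C=C/OC(=O)OCC(Cl)(Cl)Cl)CC[C@@H]1O[Si](C)(C)C(C)(C)C | intermediate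
21 | 2,2,2-trichloroethyl (E)-2-[(2R,5S,6R)-5-{[tert-butyl(dimethyl)silyl]oxy}-6-[4-({[tert-butyl(dimethyl)silyl]oxy}methyl)-2-oxopent-4-en-1-yl]-2,6-dimethyloxan-2-yl]ethenyl carbonate | C=C(CO[Si](C)(C)C(C)(C)C)CC(=O)C[C@@]1(C)O[C@@](C)(/C=C/OC(=O)OCC(Cl)(Cl)Cl)CC[C@@H]1O[Si](C)(C)C(C)(C)C | intermediate
22 | 2,2,2-trichloroethyl (E)-2-[(2R,5S,6R)-5-{[tert-butyl(dimethyl)silyl]oxy}-6-[4-({[tert-butyl(dimethyl)silyl]oxy}methyl)-3-diazo-2-oxopent-4-en-1-yl]-2,6-dimethyloxan-2-yl]ethenyl carbonate (vinyl diazoketone, key-step precursor) | C=C(CO[Si](C)(C)C(C)(C)C)C(=[N+]=[N-])C(=O)C[C@@]1(C)O[C@@](C)(/C=C/OC(=O)OCC(Cl)(Cl)Cl)CC[C@@H]1O[Si](C)(C)C(C)(C)C | intermediate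
23 | bicyclic oxonium ylide (O+ bonded to C4, C7 and C10; C7=C8 enolate), drawn metal-free | [O-]C1=C(C(=C)CO[Si](C)(C)C(C)(C)C)[O+]2[C@@](C)(/C=C/OC(=O)OCC(Cl)(Cl)Cl)CC[C@H](O[Si](C)(C)C(C)(C)C)[C@@]2(C)C1 | intermediate (not isolated)
24 | (1S,4Z,6R,7R,10R)-1-{[tert-butyl(dimethyl)silyl]oxy}-7-[3-{[tert-butyl(dimethyl)silyl]oxy}prop-1-en-2-yl]-4,10-dimethyl-8-oxo-7,10-epoxycyclodec-4-en-6-yl 2,2,2-trichloroethyl carbonate (key-step product) | O=C1C[C@@]2(C)O[C@]1(C(=C)CO[Si](C)(C)C(C)(C)C)[C@H](OC(=O)OCC(Cl)(Cl)Cl)/C=C(C)\CC[C@@H]2O[Si](C)(C)C(C)(C)C | intermediate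
25 | (1S,4Z,6R,7S,8S,10R)-8-hydroxy analogue of 24 | O[C@H]1C[C@@]2(C)O[C@]1(C(=C)CO[Si](C)(C)C(C)(C)C)[C@H](OC(=O)OCC(Cl)(Cl)Cl)/C=C(C)\CC[C@@H]2O[Si](C)(C)C(C)(C)C | intermediate
26 | (1S,4Z,6R,7S,8S,10R)-8-methacrylate, 6-(2,2,2-trichloroethyl carbonate), 1- and 12-TBS ethers | C=C(C)C(=O)O[C@H]1C[C@@]2(C)O[C@]1(C(=C)CO[Si](C)(C)C(C)(C)C)[C@H](OC(=O)OCC(Cl)(Cl)Cl)/C=C(C)\CC[C@@H]2O[Si](C)(C)C(C)(C)C | intermediate
27 | (1S,4Z,6R,7R,8S,10R)-6-hydroxy-8-methacrylate, 1- and 12-TBS ethers | C=C(C)C(=O)O[C@H]1C[C@@]2(C)O[C@]1(C(=C)CO[Si](C)(C)C(C)(C)C)[C@H](O)/C=C(C)\CC[C@@H]2O[Si](C)(C)C(C)(C)C | intermediate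
28 | (1S,4R,5S,6R,7R,8S,10R)-4,5-epoxy-6-hydroxy-8-methacrylate, 1- and 12-TBS ethers | C=C(C)C(=O)O[C@H]1C[C@@]2(C)O[C@]1(C(=C)CO[Si](C)(C)C(C)(C)C)[C@H](O)[C@@H]1O[C@]1(C)CC[C@@H]2O[Si](C)(C)C(C)(C)C | intermediate
29 | (1S,4R,5S,6R,7R,8S,10R)-4,5-epoxy-1,6,12-triol 8-methacrylate | C=C(C)C(=O)O[C@H]1C[C@@]2(C)O[C@]1(C(=C)CO)[C@H](O)[C@@H]1O[C@]1(C)CC[C@@H]2O | intermediate
30 | C12 enal of 29 (C11(=CH2)–CHO, C6 and C1 hydroxyls free) | C=C(C)C(=O)O[C@H]1C[C@@]2(C)O[C@]1(C(=C)C=O)[C@H](O)[C@@H]1O[C@]1(C)CC[C@@H]2O | intermediate (not isolated)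
31 | C12 lactol (C6–O–C12(OH), both C12 epimers) | C=C(C)C(=O)O[C@H]1C[C@@]2(C)O[C@@]13C(=C)C(O)O[C@@H]3[C@@H]1O[C@]1(C)CC[C@@H]2O | intermediate (not isolated)
32 | (1S,4R,5S,6R,7S,8S,10R)-1-hydroxy-6,12-olide 8-methacrylate (1-hydroxy analogue of the target) | C=C(C)C(=O)O[C@H]1C[C@@]2(C)O[C@@]13C(=C)C(=O)O[C@@H]3[C@@H]1O[C@]1(C)CC[C@@H]2O | intermediate
33 | CNP0241021.1, (4R,5S,6R,7S,8S,10R) | C=C(C)C(=O)O[C@H]1C[C@@]2(C)O[C@@]13C(=C)C(=O)O[C@@H]3[C@@H]1O[C@]1(C)CCC2=O | target

## Step count and risk

Total step count: 26. Longest linear sequence: 23 (steps 1–12 and 16–26 from (R)-linalool); steps 13–15 prepare the allylboronate.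

**Step 19 (key step, proposed new method).**
- Most likely to go wrong: diversion of the vinylcarbenoid before ylide formation (cyclopropene formation, insertion into the C1–H bond, or cyclisation of the vinyl diazo unit to a pyrazole before the catalyst engages it). Alternatively, rearrangement through the other chair (alkenyl arm axial) would give the E-olefin with the opposite C6 configuration. Both risks arise because the carbenoid carbon carries a donor substituent and both ether carbons are fully substituted.

**Step 11 (enol carbonate).**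
- Most likely to go wrong: E1cB loss of the ring oxygen from the aldehyde enolate, or incomplete E selectivity, because the enolate carries a β-alkoxy leaving group and is trapped under kinetic conditions.
- Fallback (12 back to 13): soft enolisation of 12 with trimethylsilyl triflate and triethylamine, which forms no free enolate and allows acid-catalysed equilibration to the E isomer, gives trimethylsilyl enol ether F1. Cleavage with methyllithium at −78 °C and immediate quench with the chloroformate returns to 13.

**Step 12 (hydroboration and oxidation to the aldehyde).**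
- Most likely to go wrong: loss of the activated enol carbonate during oxidation of the B–C bond, or incomplete oxidation of the hindered borane.
- Fallback (13 directly to 15): the vinyl group is converted by an aldehyde-selective (anti-Markovnikov) Wacker oxidation under nitrite co-catalysis, which the adjacent fully substituted ether carbon should favour. No new compound is involved.

**Step 20 (C8 reduction).**
- Most likely to go wrong: poor facial selectivity if the substrate's own bias opposes the catalyst, since both faces of the ketone are flanked by large groups on C7.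
- Fallback (24 to 26): accept the other face. A bulky hydride (L-Selectride) gives 8-epi alcohol F2, which is esterified with inversion by a Mitsunobu reaction with methacrylic acid to reach 26 directly.

**Step 23 (directed epoxidation).**
- Most likely to go wrong: oxygen delivery to the wrong olefin face if the bridged ring does not adopt the conformation that simple medium-ring allylic alcohols use, or competing epoxidation of C11=C13.
- Fallback (26 to 28): go through a halohydrin on 26. N-Bromosuccinimide in aqueous DME forms the bromonium ion on the exposed face and water opens it at the tertiary C4 to give bromohydrin F3. DBU closes the epoxide with inversion at C5, so the oxygen ends on the face opposite to direct attack, giving epoxy carbonate F4. Zinc with ammonium acetate removes the carbonate and returns to 28.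

## Further compounds

F1 | step 11 | (E)-trimethylsilyl enol ether of 12 | C=C[C@@]1(C)O[C@@](C)(/C=C/O[Si](C)(C)C)CC[C@@H]1O[Si](C)(C)C(C)(C)C
F0 | step 12 | none | none
F2 | step 20 | 8-epi alcohol (8R epimer of 25) | O[C@@H]1C[C@@]2(C)O[C@]1(C(=C)CO[Si](C)(C)C(C)(C)C)[C@H](OC(=O)OCC(Cl)(Cl)Cl)/C=C(C)\CC[C@@H]2O[Si](C)(C)C(C)(C)C
F3 | step 23 | bromohydrin of 26 (C5–Br, C4–OH) | C=C(C)C(=O)O[C@H]1C[C@@]2(C)O[C@]1(C(=C)CO[Si](C)(C)C(C)(C)C)[C@H](OC(=O)OCC(Cl)(Cl)Cl)[C@@H](Br)[C@](C)(O)CC[C@@H]2O[Si](C)(C)C(C)(C)C
F4 | step 23 | 4,5-epoxide of 26 (C6 carbonate retained) | C=C(C)C(=O)O[C@H]1C[C@@]2(C)O[C@]1(C(=C)CO[Si](C)(C)C(C)(C)C)[C@H](OC(=O)OCC(Cl)(Cl)Cl)[C@@H]1O[C@]1(C)CC[C@@H]2O[Si](C)(C)C(C)(C)C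
A1 | alternative 1 | spiro tetrahydrofuran–γ-lactone with C1 primary alcohol (C8 OTBS, C5 OPMB) | CC(C)(C)[Si](C)(C)O[C@H]1C[C@@](CO)(C)O[C@@]13CC(=O)O[C@@H]3COCc4ccc(OC)cc4
A2 | alternative 2 | bicyclic Z-allylic alcohol, seco-lactone (C8 methacrylate, C1 ketone, C12 2-(trimethylsilyl)ethyl ester) | C=C(C)C(=O)O[C@H]1C[C@@]2(C)O[C@]1(C(=C)C(=O)OCC[Si](C)(C)C)[C@H](O)/C=C(C)\CCC2=O
A3 | alternative 3 | α-chloro-α-methyl spiro-γ-lactone on the oxabicycle (8-epi triethylsilyl ether, C1 OTBS) | CC[Si](CC)(CC)O[C@@H]1C[C@@]2(C)O[C@@]13[C@](C)(Cl)C(=O)O[C@@H]3/C=C(C)\CC[C@@H]2O[Si](C)(C)C(C)(C)C
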